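Numbering used throughout: isochromene core C1, O2, C3, C4, C4a, C5–C8, C8a; lactone O1′, C2′–C6′.

## Structural features

The target is a 7,8-dihydro-6H-isochromen-6-one: a pyran (O2, C1, C3, C4, C4a, C8a) fused through C4a–C8a to a carbocycle carrying chlorine at C5, the ketone at C6, a methyl-bearing tertiary alcohol at C7 and, at C8, a C–C bond to C3′ of a (6S)-6-methyloxane-2,4-dione. C3 bears the (1E,3E,5S)-3,5-dimethylhepta-1,3-dienyl chain. C7 and C8 are contiguous stereocentres with the C7 oxygen and C3′ on the same face. C3′ lies between two carbonyls and is stereolabile, and the side-chain and C6′ methyl centres are remote and best taken from the chiral pool. The doubly vinylogous ester chromophore (O2–C1=C8a and O2–C3=C4 conjugated with C4a=C5–C6=O) is attacked by nucleophiles at C1 and is easily dehydrogenated. The diene is sensitive to electrophilic oxidants, the tertiary α-ketol to base, and the β-keto lactone is acidic. The real difficulty is the fully substituted C7 carbinol: an external oxidant would approach the C6 enol anti to the C8 substituent and put oxygen trans to C3′. The key step exploits two facts: the carboxyl carbon C2′ of an acetic acid arm on C8 is exactly one five-membered ring away from C7, and the C6 ketone, flanked on its other side by the sp2, chlorinated C5, can enolise only towards C7.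

## Logic of the disconnections

23 ⇒ 20 + 21. The C3′–C4′ bond and the O1′–C2′ ester bond are cut, and C2′ is re-attached to the C7 oxygen. The six-membered lactone is a 5-hydroxy-3-oxo acid, and in 20 the C7 oxygen is both protected and activated as a strained ester of the same carboxyl. Four carbons and the C6′ stereocentre move into commercial 21. The forward step must acylate the enolate of 20 at C3′ with acyl–oxygen cleavage of 21, then pass C2′ from O7 to the new C6′ oxygen; C3′ is left to thermodynamic control.

20 ⇒ 19. The C7–O bond is cut. This removes the oxygen from C7 and turns the stereochemical problem into ring strain: a five-membered lactone spanning C7 and C8 can only be cis-fused. The forward step must oxidise the C6 enol at C7 with the tethered carboxylate as the only nucleophile, without touching the diene and without dehydrogenating C7–C8.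

19 ⇒ 17 ⇒ 16. A carboxyl is added back on C7 (C7–CO2allyl) and the arm acid is traced to a primary alcohol. A quaternary C7 cannot enolise, so it is inert to trivalent iodine while the arm is oxidised, it cannot quench the enolate in the annulation, and it makes the two ring carbonyls sterically different. The demand is that both unmaskings be neutral, hence an allyl ester removed by zerovalent palladium and not a base hydrolysis, which the chromophore would not tolerate.

16 ⇒ 14 + 4. The C4–C4a and O2–C1 bonds are cut. The pyran and the whole side chain are removed in one move, leaving a monocyclic chloroenone with C1 as an acetal. The forward step needs C4a to be the only position open to substitution and C1 to stay masked until acid is added.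

14 ⇒ 12 ⇒ 11 ⇒ 10. The C8a–C1 bond and the two C–Cl bonds are cut. C1 is introduced after the chloroenone is made, so its position is fixed by mechanism: only C8a has enolisable hydrogens once C7 is quaternary. Chloride is placed at C4a rather than C6 because C6 is shielded by the quaternary neighbour. C5 is chlorinated at the dione stage, before any diene is present.

10 ⇒ 9. The C5–C6 bond is cut (retro-Claisen). The arm is carried as a silyl ether because an ester arm would offer a second, less hindered electrophile for six-membered ring closure and would destroy the stereocentre by symmetry. The forward step needs the kinetic methyl-ketone enolate, which cannot undergo retro-Michael.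

9 ⇒ 8 ⇒ 6 + 7. The C7–CH3 bond and then the C7–C8 bond are cut. The unsubstituted malonate is the better-behaved donor for catalytic asymmetric Michael addition to an aliphatic enone, so the methyl group is added afterwards. The acceptor 6 has no acidic γ-hydrogens, which an ester arm would create. The forward Michael step sets C8, the only stereocentre of the core that must be made.

6 ⇒ 5 and 4 ⇒ 3 ⇒ 1. Three C=C bonds are cut by carbonyl olefination with stabilised ylides, which should give E alkenes. The side-chain stereocentre comes from 1 and must survive the aldehyde stage, so 2 is not isolated.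

## Other disconnections considered

Alternative 1: The cut is C4–C4a and O2–C1 on the fully elaborated, protected target. In the forward step the lithium enolate of 4 would substitute chloride at C4a of the chloroenone acetal A1 (C7 silyl ether and allyl-protected lactone in place); acid would then close the C3 enol oxygen onto C1 to give the protected target A2.
- In favour: high convergence, and the diene is introduced last and never meets an oxidant. On this point the alternative is better than the chosen plan.
- Equal: the bond-forming chemistry is the same as step 10 of the chosen route.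
- Against: A1 must already hold the C7 carbinol cis to C3′, so the cut relocates the central stereochemical problem instead of solving it. A basic enolate has to pass an electrophilic lactone enol ether, and C4a is next to a fully substituted silyloxy carbon. Two deprotections follow, one with zerovalent palladium on the finished chromophore, against one step after the key step here.
- Overall: equal in mechanism, better in convergence, weaker in that the C7 oxygen needs a separate answer.

Alternative 2: The cut is C7–C8 and C4a–C8a. A Diels–Alder reaction of the 3-methoxy-2-methylfuran A3 with the (E)-enal A4 under Me2AlCl would give the 7-oxanorbornene A5, whose bridge oxygen becomes the C7 oxygen.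
- In favour: two C–C bonds, the carbocycle and both C7 and C8 are made at once, the cis O/C3′ relationship follows from exo placement of C3′, and no oxidation is needed. In bond and redox economy the alternative is better than the chosen plan.
- Against: furan cycloadditions are reversible, and the required endo-formyl/exo-C3′ mode and the absolute face are not secured by the remote C6′ centre. The Lewis acid meets an acid-labile methoxyfuran and a dienyl ketone. After the key step the bridge must be opened at C4a, the pyran closed, C5 chlorinated and the lactone unmasked, all with the diene present.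
- Overall: more ambitious per step, but stereochemical certainty is lower than a catalytic Michael addition followed by a strain-controlled lactonisation; step count is probably similar.

Alternative 3: The cut is O2–C3 and C8–C3′. With Ph3PAuNTf2 the aldehyde oxygen of the ortho-quinol alkynyl dienal A6 would add to the alkyne, and the β-keto ester tethered on the C7 oxygen would add to C8 of the resulting benzopyrylium, giving the lactone A7.
- Equal: the stereochemical logic is the same as in the chosen plan, a two-atom tether between the C7 oxygen and C8, with the roles reversed.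
- In favour: the C4′ chain is already attached, so the late β-lactone acylation is avoided, and the route from an aromatic aldehyde would be shorter. On the endgame and on step economy the alternative is better.
- Against: A6 must be enantioenriched at C7, which requires an asymmetric oxidative dearomatisation of a phenol and handling of a dimerisation-prone acyl quinol. The carbon nucleophile may add at C1 instead of C8. Cationic gold meets a diene.
- Overall: shorter, but the absolute configuration rests on a harder asymmetric step than the Michael addition used here.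

Key step: step 13

Remarks on the chemistry (assumptions):
- 23 is drawn as the open 2,4-dioxo tautomer; C3′ is stereolabile, so its configuration is taken as thermodynamically set, and enol or C7–O hemiketal forms count as the same compound.
- C7 of 10–18, C8a of 14 and 15 and C3′ of 22 are inconsequential centres carried as epimer mixtures and left unassigned in the SMILES; 19 is drawn as the trans C7 epimer, and either epimer serves in step 13.
- The C8 descriptor changes from R in 19 to S in 20 and 23 only through CIP priorities; the spatial arrangement is the same, and the structures of 1, 19, 20 and 21 are consistent with 23.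
- The catalyst antipode in step 4 is chosen to give (S)-8; the sense of induction is assigned by analogy and would be confirmed before scale-up.
- 1, 5, 7, 21 and the three phosphorus ylides are taken to be commercial.

## Route

Step 1
Reactants: 1 (S)-2-methylbutan-1-ol
Product: 3 (2E,4S)-2,4-dimethylhex-2-enal, via (S)-2-methylbutanal 2 (not isolated)
Conditions: TEMPO (10 mol %), PhI(OAc)2 (1.1 equiv), ClCH2CH2Cl, rt; aq. NaHCO3 wash; then Ph3P=C(Me)CHO (1.2 equiv), 70 °C
Reagents that add atoms: 2-(triphenylphosphoranylidene)propanal, CC(C=O)=P(c1ccccc1)(c1ccccc1)c1ccccc1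
Why: Oxoammonium oxidation stops at the aldehyde under non-basic conditions that should leave the α-stereocentre intact, and the volatile, epimerisable aldehyde is consumed at once in a Wittig olefination. The formyl-stabilised ylide should give the E trisubstituted enal.

Step 2
Reactants: 3 (2E,4S)-2,4-dimethylhex-2-enal
Product: 4 (3E,5E,7S)-5,7-dimethylnona-3,5-dien-2-one
Conditions: Ph3P=CHC(O)Me (1.3 equiv), toluene, 90 °C
Reagents that add atoms: 1-(triphenylphosphoranylidene)propan-2-one, CC(=O)C=P(c1ccccc1)(c1ccccc1)c1ccccc1
Why: Wittig olefination with an acetyl-stabilised ylide should give the E disubstituted alkene. The stereocentre is remote from the reacting carbonyl.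

Step 3
Reactants: 5 3-[(tert-butyldimethylsilyl)oxy]propanal
Product: 6 (E)-6-[(tert-butyldimethylsilyl)oxy]hex-3-en-2-one
Conditions: Ph3P=CHC(O)Me (1.1 equiv), CH2Cl2, rt to 40 °C
Reagents that add atoms: 1-(triphenylphosphoranylidene)propan-2-one, CC(=O)C=P(c1ccccc1)(c1ccccc1)c1ccccc1
Why: Wittig olefination with a stabilised ylide is E-selective and non-basic, so β-elimination of the silyloxy group should not compete.

Step 4
Reactants: 6 (E)-6-[(tert-butyldimethylsilyl)oxy]hex-3-en-2-one; 7 diallyl malonate
Product: 8 diallyl 2-[(3S)-1-[(tert-butyldimethylsilyl)oxy]-5-oxohexan-3-yl]malonate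
Conditions: chiral primary amine–thiourea from trans-cyclohexane-1,2-diamine (10 mol %), PhCO2H (10 mol %), toluene, rt
Reagents that add atoms: none
Why: Asymmetric Michael addition under iminium and hydrogen-bond catalysis: the primary amine activates the enone as an iminium ion and the thiourea delivers the malonate enol to one face of the β-carbon, which sets C8. The acceptor has no acidic γ-hydrogens and the unsubstituted malonate is the standard donor for this catalyst class.

Step 5
Reactants: 8 diallyl 2-[(3S)-1-[(tert-butyldimethylsilyl)oxy]-5-oxohexan-3-yl]malonate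
Product: 9 diallyl 2-[(3S)-1-[(tert-butyldimethylsilyl)oxy]-5-oxohexan-3-yl]-2-methylmalonate
Conditions: NaH (1.1 equiv), THF–DMF, 0 °C; MeI (2 equiv), 0 °C to rt
Reagents that add atoms: iodomethane, CI
Why: Malonate alkylation: the malonate C–H is far more acidic than the ketone α-hydrogens, so only C7 is methylated. The fully deprotonated malonate cannot leave in a retro-Michael reaction, so C8 should keep its configuration.

Step 6
Reactants: 9 diallyl 2-[(3S)-1-[(tert-butyldimethylsilyl)oxy]-5-oxohexan-3-yl]-2-methylmalonate
Product: 10 allyl (6S)-6-{2-[(tert-butyldimethylsilyl)oxy]ethyl}-1-methyl-2,4-dioxocyclohexane-1-carboxylate (C1 epimers)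
Conditions: LiN(iPr)2 (2.2 equiv), THF, −78 °C to 0 °C; aq. NH4Cl
Reagents that add atoms: none
Why: Intramolecular Claisen (Dieckmann-type) acylation: the kinetic methyl-ketone enolate attacks one allyl ester in a 6-exo-trig closure and the dione is held as its enolate by the second equivalent of base. The kinetic enolate cannot expel the malonate, and the silyl ether arm offers no competing ester electrophile. The new C7 centre is uncontrolled and is erased in step 12.

Step 7
Reactants: 10 allyl (6S)-6-{2-[(tert-butyldimethylsilyl)oxy]ethyl}-1-methyl-2,4-dioxocyclohexane-1-carboxylate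
Product: 11 allyl (6S)-6-{2-[(tert-butyldimethylsilyl)oxy]ethyl}-3-chloro-4-hydroxy-1-methyl-2-oxocyclohex-3-ene-1-carboxylate (enol form of the 3-chloro-2,4-dione)
Conditions: N-chlorosuccinimide (1.05 equiv), CH2Cl2, 0 °C
Reagents that add atoms: N-chlorosuccinimide, O=C1CCC(=O)N1Cl
Why: Electrophilic α-chlorination of a 1,3-dione enol: C5 is the only doubly activated carbon. Chlorinating here, before the diene exists, avoids a late chlorination of the chromophore.

Step 8
Reactants: 11 allyl (6S)-6-{2-[(tert-butyldimethylsilyl)oxy]ethyl}-3-chloro-4-hydroxy-1-methyl-2-oxocyclohex-3-ene-1-carboxylate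
Product: 12 allyl (6S)-6-{2-[(tert-butyldimethylsilyl)oxy]ethyl}-3,4-dichloro-1-methyl-2-oxocyclohex-3-ene-1-carboxylate
Conditions: (COCl)2 (1.3 equiv), DMF (cat.), CH2Cl2, 0 °C to rt
Reagents that add atoms: oxalyl chloride, O=C(Cl)C(=O)Cl
Why: Vilsmeier-type conversion of a 1,3-dione enol into a β-chloro enone by O-activation and chloride addition–elimination. Chloride should enter at C4a, which is flanked by a CH2 group, and not at C6, which is shielded by the quaternary C7.

Step 9
Reactants: 12 allyl (6S)-6-{2-[(tert-butyldimethylsilyl)oxy]ethyl}-3,4-dichloro-1-methyl-2-oxocyclohex-3-ene-1-carboxylate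
Product: 14 allyl (6S)-6-{2-[(tert-butyldimethylsilyl)oxy]ethyl}-3,4-dichloro-5-(dimethoxymethyl)-1-methyl-2-oxocyclohex-3-ene-1-carboxylate (C5 epimers), via silyl dienol ether 13 (not isolated)
Conditions: Me3SiOTf (2.5 equiv), iPr2NEt (3 equiv), CH2Cl2, −78 °C to 0 °C; then HC(OMe)3 (3 equiv), −78 °C to −20 °C; pyridine, aq. NaHCO3
Reagents that add atoms: trimethyl orthoformate, COC(OC)OC
Why: Soft enolisation can only remove a C8a hydrogen because C7 is quaternary, giving the extended silyl dienol ether. A vinylogous Mukaiyama reaction with the dimethoxycarbenium ion should then occur at the γ-carbon C8a, since attack at the chlorinated C5 would give an unconjugated quaternary centre. Loss of the silyl group from the single oxygen returns the chloroenone, so no regioisomer is possible.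

Step 10
Reactants: 14 allyl (6S)-6-{2-[(tert-butyldimethylsilyl)oxy]ethyl}-3,4-dichloro-5-(dimethoxymethyl)-1-methyl-2-oxocyclohex-3-ene-1-carboxylate; 4 (3E,5E,7S)-5,7-dimethylnona-3,5-dien-2-one
Product: 16 allyl (8S)-5-chloro-3-[(1E,3E,5S)-3,5-dimethylhepta-1,3-dien-1-yl]-8-(2-hydroxyethyl)-7-methyl-6-oxo-7,8-dihydro-6H-isochromene-7-carboxylate (C7 epimers), via diketone 15 (not isolated)
Conditions: 4 (2.2 equiv), LiN(SiMe3)2 (2.2 equiv), THF, −78 °C; 14, −78 °C to −20 °C; then TsOH·H2O (3 equiv), THF–MeOH–H2O, 0 °C to rt
Reagents that add atoms: none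
Why: A [3+3] pyran annulation: the kinetic lithium enolate of the methyl ketone substitutes chloride at C4a by addition–elimination (vinylogous acyl substitution). Acid then ionises the acetal, the C3 enol oxygen closes on C1 (6-exo-trig) and methanol is lost to give the C1=C8a enol ether, while the silyl ether is cleaved. The quaternary C7 leaves no acidic hydrogen next to C6 that could quench the enolate.

Step 11
Reactants: 16 allyl (8S)-5-chloro-3-[(1E,3E,5S)-3,5-dimethylhepta-1,3-dien-1-yl]-8-(2-hydroxyethyl)-7-methyl-6-oxo-7,8-dihydro-6H-isochromene-7-carboxylate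
Product: 17 2-[(8S)-7-[(allyloxy)carbonyl]-5-chloro-3-[(1E,3E,5S)-3,5-dimethylhepta-1,3-dien-1-yl]-7-methyl-6-oxo-7,8-dihydro-6H-isochromen-8-yl]acetic acid (C7 epimers)
Conditions: TEMPO (20 mol %), PhI(OAc)2 (2.2 equiv), MeCN–pH 7 buffer (1:1), rt
Reagents that add atoms: water, O
Why: Oxoammonium oxidation of the primary alcohol to the aldehyde and, through its hydrate, to the acid, under conditions commonly used beside alkenes. The C6 ketone cannot enolise while C7 is quaternary, so the trivalent iodine co-oxidant has no access to C7 at this stage.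

Step 12
Reactants: 17 2-[(8S)-7-[(allyloxy)carbonyl]-5-chloro-3-[(1E,3E,5S)-3,5-dimethylhepta-1,3-dien-1-yl]-7-methyl-6-oxo-7,8-dihydro-6H-isochromen-8-yl]acetic acid
Product: 19 2-[(7R,8R)-5-chloro-3-[(1E,3E,5S)-3,5-dimethylhepta-1,3-dien-1-yl]-7-methyl-6-oxo-7,8-dihydro-6H-isochromen-8-yl]acetic acid, via keto diacid 18 (not isolated)
Conditions: Pd(PPh3)4 (5 mol %), HCO2H (3 equiv), Et3N (4 equiv), THF, rt, argon; acidify to pH 4
Reagents that add atoms: none
Why: Tsuji–Trost deallylation with formate as hydride donor: zerovalent palladium ionises the allyl ester, the π-allyl unit is reduced to propene so C-allylation is avoided, and the β-keto acid decarboxylates at room temperature. Protonation at C7 gives the 7-deoxy acid; its C7 configuration is irrelevant for the next step.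

Step 13
Reactants: 19 2-[(7R,8R)-5-chloro-3-[(1E,3E,5S)-3,5-dimethylhepta-1,3-dien-1-yl]-7-methyl-6-oxo-7,8-dihydro-6H-isochromen-8-yl]acetic acid
Product: 20 (6aS,9aS)-5-chloro-3-[(1E,3E,5S)-3,5-dimethylhepta-1,3-dien-1-yl]-6a-methyl-9,9a-dihydro-6H-furo[2,3-h]isochromene-6,8(6aH)-dione (cis-fused γ-lactone from the C7 oxygen to the C8 arm)
Conditions: PhI(OAc)2 (1.2 equiv), CF3CH2OH–CH2Cl2 (1:4), −20 °C to 0 °C, argon, dark
Reagents that add atoms: none
Why: The carboxylic acid exchanges onto PhI(OAc)2 and the C6 ketone enolises under acid catalysis, which is possible only towards C7; the enol attacks trivalent iodine to give a C7-bound (or O-bound) iodanyl ketone. The carboxylate oxygen then displaces the iodanyl group at C7 with loss of iodobenzene, a 5-exo-tet closure that forms the C7–O bond and the γ-lactone ring. The closest known reaction type is the hypervalent-iodine α-acyloxylation of ketones in its intramolecular form, the oxidative lactonisation of 5-oxo carboxylic acids to keto γ-lactones. The new stereocentre C7 is controlled by C8 through the two-atom tether: a five-membered lactone can span C7 and C8 only in the cis-fused sense, so oxygen arrives cis to the arm from either C7 epimer of 19. Site selectivity is secured because C5 is sp2 and chlorinated; chemoselectivity against the diene is expected because PhI(OAc)2 without strong acid is a weak alkene oxidant and the diene is deactivated by conjugation with the ketone. Lactonisation should beat β-elimination towards C8 because the nucleophile is held next to C7, the temperature is low and no base is present; trifluoroethanol assists ionisation of the C7–iodine bond, which makes substitution at the fully substituted, carbonyl-flanked carbon feasible.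

Step 14
Reactants: 20 (6aS,9aS)-5-chloro-3-[(1E,3E,5S)-3,5-dimethylhepta-1,3-dien-1-yl]-6a-methyl-9,9a-dihydro-6H-furo[2,3-h]isochromene-6,8(6aH)-dione; 21 (S)-4-methyloxetan-2-one
Product: 23 (3R,6S)-3-[(7S,8S)-5-chloro-3-[(1E,3E,5S)-3,5-dimethylhepta-1,3-dien-1-yl]-7-hydroxy-7-methyl-6-oxo-7,8-dihydro-6H-isochromen-8-yl]-6-methyloxane-2,4-dione, via acyl lactone 22 (not isolated)
Conditions: LiN(SiMe3)2 (2.1 equiv), THF, −78 °C; 21 (1.5 equiv), −78 °C to 0 °C; aq. NH4Cl
Reagents that add atoms: none
Why: Claisen-type acylation: the lithium enolate of the γ-lactone attacks the strained β-lactone carbonyl with acyl–oxygen cleavage, so the C6′ stereocentre is not touched. The liberated C6′ alkoxide then takes over C2′ (6-exo-trig, or via the acylketene), releasing the C7 alkoxide; the strongly acidic pyran-2,4-dione is the thermodynamic sink. C3′ equilibrates through the enolate.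

## Compound list

1 | (S)-2-methylbutan-1-ol | CC[C@H](C)CO | starting material
2 | (S)-2-methylbutanal | CC[C@H](C)C=O | intermediate (not isolated)
3 | (2E,4S)-2,4-dimethylhex-2-enal | CC[C@H](C)/C=C(C)/C=O | intermediate
4 | (3E,5E,7S)-5,7-dimethylnona-3,5-dien-2-one | CC[C@H](C)/C=C(C)/C=C/C(C)=O | intermediate
5 | 3-[(tert-butyldimethylsilyl)oxy]propanal | O=CCCO[Si](C)(C)C(C)(C)C | starting material
6 | (E)-6-[(tert-butyldimethylsilyl)oxy]hex-3-en-2-one | CC(=O)/C=C/CCO[Si](C)(C)C(C)(C)C | intermediate
7 | diallyl malonate | C=CCOC(=O)CC(=O)OCC=C | starting material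
8 | diallyl 2-[(3S)-1-[(tert-butyldimethylsilyl)oxy]-5-oxohexan-3-yl]malonate | CC(=O)C[C@H](CCO[Si](C)(C)C(C)(C)C)C(C(=O)OCC=C)C(=O)OCC=C | intermediate
9 | diallyl 2-[(3S)-1-[(tert-butyldimethylsilyl)oxy]-5-oxohexan-3-yl]-2-methylmalonate | CC(=O)C[C@H](CCO[Si](C)(C)C(C)(C)C)C(C)(C(=O)OCC=C)C(=O)OCC=C | intermediate
10 | allyl (6S)-6-{2-[(tert-butyldimethylsilyl)oxy]ethyl}-1-methyl-2,4-dioxocyclohexane-1-carboxylate | O=C1CC(=O)C(C)(C(=O)OCC=C)[C@@H](CCO[Si](C)(C)C(C)(C)C)C1 | intermediate
11 | allyl (6S)-6-{2-[(tert-butyldimethylsilyl)oxy]ethyl}-3-chloro-4-hydroxy-1-methyl-2-oxocyclohex-3-ene-1-carboxylate | OC1=C(Cl)C(=O)C(C)(C(=O)OCC=C)[C@@H](CCO[Si](C)(C)C(C)(C)C)C1 | intermediate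
12 | allyl (6S)-6-{2-[(tert-butyldimethylsilyl)oxy]ethyl}-3,4-dichloro-1-methyl-2-oxocyclohex-3-ene-1-carboxylate | ClC1=C(Cl)C(=O)C(C)(C(=O)OCC=C)[C@@H](CCO[Si](C)(C)C(C)(C)C)C1 | intermediate
13 | allyl (6S)-6-{2-[(tert-butyldimethylsilyl)oxy]ethyl}-3,4-dichloro-1-methyl-2-[(trimethylsilyl)oxy]cyclohexa-2,4-diene-1-carboxylate | C[Si](C)(C)OC1=C(Cl)C(Cl)=C[C@H](CCO[Si](C)(C)C(C)(C)C)C1(C)C(=O)OCC=C | intermediate (not isolated)
14 | allyl (6S)-6-{2-[(tert-butyldimethylsilyl)oxy]ethyl}-3,4-dichloro-5-(dimethoxymethyl)-1-methyl-2-oxocyclohex-3-ene-1-carboxylate | COC(OC)C1C(Cl)=C(Cl)C(=O)C(C)(C(=O)OCC=C)[C@H]1CCO[Si](C)(C)C(C)(C)C | intermediate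
15 | allyl (6S)-6-{2-[(tert-butyldimethylsilyl)oxy]ethyl}-3-chloro-5-(dimethoxymethyl)-4-[(3E,5E,7S)-5,7-dimethyl-2-oxonona-3,5-dien-1-yl]-1-methyl-2-oxocyclohex-3-ene-1-carboxylate | CC[C@H](C)/C=C(C)/C=C/C(=O)CC1=C(Cl)C(=O)C(C)(C(=O)OCC=C)[C@@H](CCO[Si](C)(C)C(C)(C)C)C1C(OC)OC | intermediate (not isolated)
16 | allyl (8S)-5-chloro-3-[(1E,3E,5S)-3,5-dimethylhepta-1,3-dien-1-yl]-8-(2-hydroxyethyl)-7-methyl-6-oxo-7,8-dihydro-6H-isochromene-7-carboxylate | CC[C@H](C)/C=C(C)/C=C/C1=CC2=C(Cl)C(=O)C(C)(C(=O)OCC=C)[C@@H](CCO)C2=CO1 | intermediate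
17 | 2-[(8S)-7-[(allyloxy)carbonyl]-5-chloro-3-[(1E,3E,5S)-3,5-dimethylhepta-1,3-dien-1-yl]-7-methyl-6-oxo-7,8-dihydro-6H-isochromen-8-yl]acetic acid | CC[C@H](C)/C=C(C)/C=C/C1=CC2=C(Cl)C(=O)C(C)(C(=O)OCC=C)[C@@H](CC(=O)O)C2=CO1 | intermediate
18 | (8S)-8-(carboxymethyl)-5-chloro-3-[(1E,3E,5S)-3,5-dimethylhepta-1,3-dien-1-yl]-7-methyl-6-oxo-7,8-dihydro-6H-isochromene-7-carboxylic acid | CC[C@H](C)/C=C(C)/C=C/C1=CC2=C(Cl)C(=O)C(C)(C(=O)O)[C@@H](CC(=O)O)C2=CO1 | intermediate (not isolated)
19 | 2-[(7R,8R)-5-chloro-3-[(1E,3E,5S)-3,5-dimethylhepta-1,3-dien-1-yl]-7-methyl-6-oxo-7,8-dihydro-6H-isochromen-8-yl]acetic acid | CC[C@H](C)/C=C(C)/C=C/C1=CC2=C(Cl)C(=O)[C@H](C)[C@@H](CC(=O)O)C2=CO1 | intermediate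
20 | (6aS,9aS)-5-chloro-3-[(1E,3E,5S)-3,5-dimethylhepta-1,3-dien-1-yl]-6a-methyl-9,9a-dihydro-6H-furo[2,3-h]isochromene-6,8(6aH)-dione | CC[C@H](C)/C=C(C)/C=C/C1=CC2=C(Cl)C(=O)[C@@]3(C)OC(=O)C[C@H]3C2=CO1 | intermediate
21 | (S)-4-methyloxetan-2-one | C[C@H]1CC(=O)O1 | starting material
22 | (6aS,9aS)-5-chloro-3-[(1E,3E,5S)-3,5-dimethylhepta-1,3-dien-1-yl]-9-[(3S)-3-hydroxybutanoyl]-6a-methyl-9,9a-dihydro-6H-furo[2,3-h]isochromene-6,8(6aH)-dione | CC[C@H](C)/C=C(C)/C=C/C1=CC2=C(Cl)C(=O)[C@@]3(C)OC(=O)C(C(=O)C[C@H](C)O)[C@H]3C2=CO1 | intermediate (not isolated)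
23 | (3R,6S)-3-[(7S,8S)-5-chloro-3-[(1E,3E,5S)-3,5-dimethylhepta-1,3-dien-1-yl]-7-hydroxy-7-methyl-6-oxo-7,8-dihydro-6H-isochromen-8-yl]-6-methyloxane-2,4-dione | CC[C@H](C)/C=C(C)/C=C/C1=CC2=C(Cl)C(=O)[C@@](C)(O)[C@@H]([C@@H]3C(=O)C[C@H](C)OC3=O)C2=CO1 | target

## Step count and least certain steps

Total: 14 steps. Longest linear sequence: 12 steps (5 → 6 → 8 → 9 → 10 → 11 → 12 → 14 → 16 → 17 → 19 → 20 → 23); the side-chain ketone 4 is made in 2 steps and joins in step 10.

Step 13 (key step). The most likely failure is loss of the iodanyl group by elimination towards C8, which dehydrogenates the ring to the aromatic quinoid, or oxidation of the dienyl chain by trivalent iodine. Both compete because substitution at the fully substituted C7 is slow and aromatisation is strongly downhill. Fallback: setting out from 19, the C6 enol is iodinated with N-iodosuccinimide and catalytic TsOH in CH2Cl2 to the 7-iodo acid F1, with iodine expected anti to the C8 arm. Silver-assisted intramolecular displacement (AgOTf, 2,6-lutidine) by the carboxylate with inversion would then give the same cis-fused lactone, returning to the route at 20.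

Step 14. The enolate may open 21 by alkyl–oxygen cleavage at C4 of the β-lactone in place of acyl transfer, or the lithium enolate of 20 may fragment to a ketene before it is acylated; the transfer of C2′ may also stall at 22. Fallback: setting out from 21 and 20, the lactone 21 is opened with MeNH(OMe)·HCl and AlMe3 to (3S)-3-hydroxy-N-methoxy-N-methylbutanamide F2, which is silylated (Et3SiCl, imidazole) to (3S)-N-methoxy-N-methyl-3-[(triethylsilyl)oxy]butanamide F3. The lithium enolate of 20 is acylated with F3 to the silyl-protected acyl lactone F4. HF·pyridine then frees the hydroxyl to give 22, and Et3N completes the translactonisation, returning to the route at 23.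

Step 10. The enolate may act as a base, removing the C8a hydrogen with loss of methoxide, or add to the C6 carbonyl, in place of substituting the hindered C4a; the hydroxyethyl arm may also trap C1 during the acid stage. Fallback: setting out from 4 and 14, the ketone 4 is condensed with pyrrolidine (TsOH cat., toluene, water removal) to the dienamine 1-[(3E,5E,7S)-5,7-dimethylnona-1,3,5-trien-2-yl]pyrrolidine F5. This neutral carbon nucleophile substitutes chloride at C4a of 14 (Et3N, MeCN) to give the vinylogous amide F6. Aqueous TsOH hydrolyses the enamine to 15 and closes the pyran, returning to the route at 16.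

Step 9. The dichloro dienol ether 13 may be too weak a nucleophile for the dimethoxycarbenium ion, or the reaction may stop at silylation. Fallback: setting out from 11, the chlorodione is converted with Me3SiOTf and Et3N into the bis(trimethylsilyl) dienol ether F7, a much more nucleophilic 1,3-dioxygenated diene. F7 reacts with HC(OMe)3 and catalytic Me3SiOTf at its terminal carbon C8a to give, after work-up, the chlorodione acetal F8. (COCl)2 with catalytic DMF then converts F8 into the chloroenone, returning to the route at 14. The cost is less secure regiocontrol in the chlorination, because C4a is then next to a branched carbon.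

Step 4. Facial selectivity may be poor, or conversion slow, with this aliphatic enone. Fallback: setting out from 5 and 7, the aldehyde 5 is olefinated with Ph3P=CHCHO to (E)-5-[(tert-butyldimethylsilyl)oxy]pent-2-enal F9. Addition of 7 under iminium catalysis with a diarylprolinol silyl ether gives the aldehyde adduct F10, a well-established reaction for aliphatic enals. MeMgBr (2.2 equiv, −78 °C; the first equivalent is consumed by the malonate C–H, which also protects the esters) gives the secondary alcohol F11, and Dess–Martin oxidation returns to the route at 8.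

## Further compounds

F1 | step 13 | 2-[(7R,8S)-5-chloro-3-[(1E,3E,5S)-3,5-dimethylhepta-1,3-dien-1-yl]-7-iodo-7-methyl-6-oxo-7,8-dihydro-6H-isochromen-8-yl]acetic acid | CC[C@H](C)/C=C(C)/C=C/C1=CC2=C(Cl)C(=O)[C@](C)(I)[C@@H](CC(=O)O)C2=CO1
F2 | step 14 | (3S)-3-hydroxy-N-methoxy-N-methylbutanamide | C[C@H](O)CC(=O)N(C)OC
F3 | step 14 | (3S)-N-methoxy-N-methyl-3-[(triethylsilyl)oxy]butanamide | C[C@H](O[Si](CC)(CC)CC)CC(=O)N(C)OC
F4 | step 14 | (6aS,9aS)-5-chloro-3-[(1E,3E,5S)-3,5-dimethylhepta-1,3-dien-1-yl]-6a-methyl-9-[(3S)-3-[(triethylsilyl)oxy]butanoyl]-9,9a-dihydro-6H-furo[2,3-h]isochromene-6,8(6aH)-dione | CC[C@H](C)/C=C(C)/C=C/C1=CC2=C(Cl)C(=O)[C@@]3(C)OC(=O)C(C(=O)C[C@H](C)O[Si](CC)(CC)CC)[C@H]3C2=CO1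
F5 | step 10 | 1-[(3E,5E,7S)-5,7-dimethylnona-1,3,5-trien-2-yl]pyrrolidine | CC[C@H](C)/C=C(C)/C=C/C(=C)N1CCCC1
F6 | step 10 | allyl (6S)-6-{2-[(tert-butyldimethylsilyl)oxy]ethyl}-3-chloro-5-(dimethoxymethyl)-4-[(3E,5E,7S)-5,7-dimethyl-2-(pyrrolidin-1-yl)nona-1,3,5-trien-1-yl]-1-methyl-2-oxocyclohex-3-ene-1-carboxylate | CC[C@H](C)/C=C(C)/C=C/C(=CC1=C(Cl)C(=O)C(C)(C(=O)OCC=C)[C@@H](CCO[Si](C)(C)C(C)(C)C)C1C(OC)OC)N1CCCC1
F7 | step 9 | allyl (6S)-6-{2-[(tert-butyldimethylsilyl)oxy]ethyl}-3-chloro-1-methyl-2,4-bis[(trimethylsilyl)oxy]cyclohexa-2,4-diene-1-carboxylate | C[Si](C)(C)OC1=C(Cl)C(O[Si](C)(C)C)=C[C@H](CCO[Si](C)(C)C(C)(C)C)C1(C)C(=O)OCC=C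
F8 | step 9 | allyl (6S)-6-{2-[(tert-butyldimethylsilyl)oxy]ethyl}-3-chloro-5-(dimethoxymethyl)-4-hydroxy-1-methyl-2-oxocyclohex-3-ene-1-carboxylate | COC(OC)C1C(O)=C(Cl)C(=O)C(C)(C(=O)OCC=C)[C@H]1CCO[Si](C)(C)C(C)(C)C
F9 | step 4 | (E)-5-[(tert-butyldimethylsilyl)oxy]pent-2-enal | O=C/C=C/CCO[Si](C)(C)C(C)(C)C
F10 | step 4 | diallyl 2-[(3S)-1-[(tert-butyldimethylsilyl)oxy]-5-oxopentan-3-yl]malonate | O=CC[C@H](CCO[Si](C)(C)C(C)(C)C)C(C(=O)OCC=C)C(=O)OCC=C
F11 | step 4 | diallyl 2-[(3S)-1-[(tert-butyldimethylsilyl)oxy]-5-hydroxyhexan-3-yl]malonate | CC(O)C[C@H](CCO[Si](C)(C)C(C)(C)C)C(C(=O)OCC=C)C(=O)OCC=C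
A1 | alternative 1 | chloroenone acetal with C7 triethylsilyl ether and allyl-protected lactone | COC(OC)C1C(Cl)=C(Cl)C(=O)[C@@](C)(O[Si](CC)(CC)CC)[C@H]1C2=C(OCC=C)C[C@H](C)OC2=O
A2 | alternative 1 | protected target (C7 triethylsilyl ether, lactone allyl enol ether) | CC[C@H](C)/C=C(C)/C=C/C1=CC2=C(Cl)C(=O)[C@@](C)(O[Si](CC)(CC)CC)[C@@H](C3=C(OCC=C)C[C@H](C)OC3=O)C2=CO1
A3 | alternative 2 | (3E,5E,7S)-1-(4-methoxy-5-methylfuran-2-yl)-5,7-dimethylnona-3,5-dien-2-one | CC[C@H](C)/C=C(C)/C=C/C(=O)Cc1cc(OC)c(C)o1
A4 | alternative 2 | (E)-3-{6-[(2S)-2-[(tert-butyldimethylsilyl)oxy]propyl]-2,2-dimethyl-4-oxo-4H-1,3-dioxin-5-yl}prop-2-enal | O=C/C=C/C1=C(C[C@H](C)O[Si](C)(C)C(C)(C)C)OC(C)(C)OC1=O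
A5 | alternative 2 | 7-oxanorbornene cycloadduct (bridge oxygen between C7 and C4a, formyl endo, C3′ exo) | CC[C@H](C)/C=C(C)/C=C/C(=O)C[C@@]12C=C(OC)[C@@](C)(O1)[C@@H](C3=C(C[C@H](C)O[Si](C)(C)C(C)(C)C)OC(C)(C)OC3=O)[C@@H]2C=O
A6 | alternative 3 | ortho-quinol alkynyl dienal with the β-keto ester on the C7 oxygen | CC[C@H](C)/C=C(C)/C=C/C#CC1=C(Cl)C(=O)[C@@](C)(OC(=O)CC(=O)C[C@H](C)O[Si](C)(C)C(C)(C)C)C=C1C=O
A7 | alternative 3 | bicyclic core with cis-fused C3′-acyl γ-lactone | CC[C@H](C)/C=C(C)/C=C/C1=CC2=C(Cl)C(=O)[C@@]3(C)OC(=O)[C@@H](C(=O)C[C@H](C)O[Si](C)(C)C(C)(C)C)[C@H]3C2=CO1
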